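**Retrosynthetic overview**
1. Target 26 ⇒ bridged ketone 25 by a last-step reduction of the C6 ketone, syn to 8-OH.
2. 25 ⇒ (C4a–C5 and C7–C8 in one operation) a (3+3) annulation of the dioxepinone β-keto acid 22 with the 3-triflyloxy-2-formyl-γ-pyrone 11. The CO2H on the CH bound to O-7B decides which carbon becomes C5 and leaves as CO2.
3. Enabling feature: C5–C6–C7, the C6 carbinol between the two aryloxy-bearing carbons of the seven-membered dioxepine ring, is the α/C=O/α′ triad of a catechol-tied dihydroxyacetone. C4a–C8a–C8 is the β-carbon/α-carbon/carbonyl carbon of an enal inside the γ-pyrone ring. C5 and C7 end as bridgeheads of a bicyclo[4.3.1] core, so the aldol cannot eliminate or aromatise.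
4. 22 ⇒ 6,7-dihydroxy-2-(2-phenylethyl)chromone 16 (7-O- then 6-O-alkylation, crossed Dieckmann closure); 11 ⇒ kojic acid 1 (Wittig chain extension, hydroxymethylation, enol triflation, oxidation).
5. Ring order: γ-pyrone (present in 1) and chromone ring of unit B (step 8), dioxepinone ring (step 12), carbocycle of unit A last (step 14).

Key step: step 14

Remark: unit A is the tetrahydrochromone half (locants C2–C8a), unit B the aromatic chromone half (locants marked B); the target SMILES corresponds to (5R,6S,7R,8S), and that configuration is planned for.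

**Route**

Step 1
Reactants: 1 kojic acid
Product: 2 5-(benzyloxy)-2-(hydroxymethyl)-4H-pyran-4-one
Conditions: BnCl, NaOH, MeOH/H2O, reflux
Reagents that add atoms: benzyl chloride, ClCc1ccccc1
Why: Williamson etherification; only the acidic enolic 5-OH is ionised, so it should be benzylated in preference to the primary alcohol.

Step 2
Reactants: 2 5-(benzyloxy)-2-(hydroxymethyl)-4H-pyran-4-one
Product: 3 5-(benzyloxy)-4-oxo-4H-pyran-2-carbaldehyde
Conditions: Dess–Martin periodinane, CH2Cl2, rt
Reagents that add atoms: none
Why: Dess–Martin oxidation of the primary alcohol should stop at the aldehyde and leave the γ-pyrone untouched.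

Step 3
Reactants: 3 5-(benzyloxy)-4-oxo-4H-pyran-2-carbaldehyde; 4 (4-methoxybenzyl)triphenylphosphonium chloride
Product: 6 5-(benzyloxy)-2-[2-(4-methoxyphenyl)ethenyl]-4H-pyran-4-one (E/Z mixture), via phosphonium ylide 5 (not isolated)
Conditions: KOtBu, THF, 0 °C; then 3, 0 °C to rt
Reagents that add atoms: none
Why: Wittig olefination of a non-enolisable aldehyde with a semistabilised benzylic ylide; the alkene geometry is irrelevant because the double bond is hydrogenated next.

Step 4
Reactants: 6 5-(benzyloxy)-2-[2-(4-methoxyphenyl)ethenyl]-4H-pyran-4-one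
Product: 7 5-hydroxy-2-[2-(4-methoxyphenyl)ethyl]-4H-pyran-4-one
Conditions: H2 (1 atm), Pd/C, EtOAc/MeOH, rt
Reagents that add atoms: none
Why: Heterogeneous hydrogenation should saturate the styryl double bond and hydrogenolyse the benzyl ether in one operation, while the γ-pyrone is reduced much more slowly.

Step 5
Reactants: 7 5-hydroxy-2-[2-(4-methoxyphenyl)ethyl]-4H-pyran-4-one; 8 formaldehyde
Product: 9 3-hydroxy-2-(hydroxymethyl)-6-[2-(4-methoxyphenyl)ethyl]-4H-pyran-4-one
Conditions: 37% aq. CH2O, NaOH, H2O/MeOH, rt; then HCl to pH 3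
Reagents that add atoms: none
Why: Aldol-type hydroxymethylation of the oxido-pyranone anion at the free ring position next to the enolic OH, as known for kojic acid and allomaltol; this carbon becomes C8.

Step 6
Reactants: 9 3-hydroxy-2-(hydroxymethyl)-6-[2-(4-methoxyphenyl)ethyl]-4H-pyran-4-one
Product: 10 2-(hydroxymethyl)-6-[2-(4-methoxyphenyl)ethyl]-4-oxo-4H-pyran-3-yl trifluoromethanesulfonate
Conditions: PhNTf2, Et3N, CH2Cl2, 0 °C to rt
Reagents that add atoms: N-phenylbis(trifluoromethanesulfonimide), O=S(=O)(N(c1ccccc1)S(=O)(=O)C(F)(F)F)C(F)(F)F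
Why: Chemoselective O-sulfonylation; PhNTf2 triflates the acidic enol as its ammonium enolate and should not react with the neutral primary alcohol.

Step 7
Reactants: 10 2-(hydroxymethyl)-6-[2-(4-methoxyphenyl)ethyl]-4-oxo-4H-pyran-3-yl trifluoromethanesulfonate
Product: 11 2-formyl-6-[2-(4-methoxyphenyl)ethyl]-4-oxo-4H-pyran-3-yl trifluoromethanesulfonate
Conditions: Dess–Martin periodinane, CH2Cl2, rt
Reagents that add atoms: none
Why: Dess–Martin oxidation under neutral conditions should give the β-triflyloxy enal (a vinylogous acyl triflate) without loss of the triflate.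

Step 8
Reactants: 12 2'-hydroxy-4',5'-dimethoxyacetophenone; 13 ethyl 3-phenylpropanoate
Product: 15 6,7-dimethoxy-2-(2-phenylethyl)-4H-chromen-4-one, via 1,3-diketone 14 (not isolated)
Conditions: NaH, THF, reflux; then HCl, MeOH, reflux
Reagents that add atoms: none
Why: Claisen condensation of the acetophenone enolate with the ester, then acid cyclodehydration of the o-hydroxyaryl 1,3-diketone (standard chromone synthesis).

Step 9
Reactants: 15 6,7-dimethoxy-2-(2-phenylethyl)-4H-chromen-4-one
Product: 16 6,7-dihydroxy-2-(2-phenylethyl)-4H-chromen-4-one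
Conditions: BBr3, CH2Cl2, −78 °C to rt; then H2O
Reagents that add atoms: none
Why: Lewis-acid ether cleavage with BBr3 should remove both aryl methyl ethers and leave the chromone intact.

Step 10
Reactants: 16 6,7-dihydroxy-2-(2-phenylethyl)-4H-chromen-4-one; 17 tert-butyl bromoacetate
Product: 18 tert-butyl {[6-hydroxy-4-oxo-2-(2-phenylethyl)-4H-chromen-7-yl]oxy}acetate
Conditions: KHCO3, DMF, 40 °C
Reagents that add atoms: none
Why: Williamson alkylation; the 7-OH is para to the pyrone carbonyl (a vinylogous acid) and should be the only phenol ionised by hydrogencarbonate, so the tert-butyl acetate arm goes on O-7B.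

Step 11
Reactants: 18 tert-butyl {[6-hydroxy-4-oxo-2-(2-phenylethyl)-4H-chromen-7-yl]oxy}acetate; 19 methyl bromoacetate
Product: 20 tert-butyl methyl diester (CH2CO2tBu on O-7B and CH2CO2Me on O-6B)
Conditions: K2CO3, acetone, 50 °C
Reagents that add atoms: none
Why: Williamson alkylation of the remaining 6-OH with the stronger base.

Step 12
Reactants: 20 tert-butyl methyl diester
Product: 21 tert-butyl dioxepinone β-keto ester (CO2tBu on the ring CH bound to O-7B)
Conditions: KOtBu, THF, 0 °C to rt; AcOH quench
Reagents that add atoms: none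
Why: Dieckmann condensation to the seven-membered 1,5-benzodioxepin-3-one ring; the methyl ester is the better acyl acceptor and the tert-butyl ester is not attacked, so the surviving ester should sit on the carbon bound to O-7B.

Step 13
Reactants: 21 tert-butyl dioxepinone β-keto ester
Product: 22 dioxepinone β-keto acid
Conditions: CF3CO2H, CH2Cl2, 0 °C; concentrated cold and used at once
Reagents that add atoms: none
Why: Acidolysis of the tert-butyl ester (loss of 2-methylpropene) at 0 °C should give the β-keto acid without decarboxylation.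

Step 14
Reactants: 22 dioxepinone β-keto acid; 11 2-formyl-6-[2-(4-methoxyphenyl)ethyl]-4-oxo-4H-pyran-3-yl trifluoromethanesulfonate
Product: 25 (5R,7S,8S)-bridged ketone (6-oxo form of the target), via quaternary keto acid 23 (not isolated), via open keto aldehyde 24 (not isolated)
Conditions: iPr2NEt (2.2 equiv), DMF, −20 °C to rt; then (S)-proline (30 mol%), rt
Reagents that add atoms: none
Why: Proposed new method: the iPr2NEt salt of 22 should react as a carboxylate-stabilised enol, at the carbon between ketone and CO2H, with the vinylogous acyl triflate 11 by conjugate addition at C4a and loss of triflate; the quaternary acid 23 should lose CO2 on warming to give 24 (the carboxyl group fixes which CH of the dioxepinone bonds to C4a and then disappears), and (S)-proline, added after the substitution so that its nitrogen is not vinylated, should close C7–C8 by an enamine aldol of the C6 ketone onto the formyl group. The closest known reaction types are the vinylic-substitution/aldol (3+3) annulation of β-halovinyl aldehydes with acetonedicarboxylate-type bis-nucleophiles, the decarboxylative C-acylation and decarboxylative conjugate addition of β-keto acids, the proline aldol of 1,3-dioxan-5-ones (the dioxepinone is a catechol-tied dihydroxyacetone) and the Hajos–Parrish cyclisation. Only the six-membered carbocycle closes, by a 6-(enolexo)-exo-trig aldol, which turns the seven-membered ring into the bicyclo[4.3.1] core. C5 and C7 can only be bridged cis, and C5 of 24 should epimerise fast through its pyrone-conjugated enol, so both antipodes funnel into one product (dynamic kinetic resolution); the proline carboxylic acid directs the formyl group to one enamine face (7S predicted for the (S)-catalyst by analogy with its dioxanone and cyclohexanone aldols; the (R)-catalyst is used if the sense proves opposite) and, by hydrogen-bonding the formyl oxygen next to the enamine nitrogen, places 8-OH pseudoaxial and trans to C7–O (8S). The step needs site selectivity for C4a over CHO and C8a, secured by the triflate leaving group and by running the substitution at −20 °C, where 1,2-adducts revert and the carboxylate does not yet decarboxylate; it also needs a product that cannot dehydrate, epimerise or aromatise, secured because C5 and C7 become bridgeheads (Bredt's rule).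

Step 15
Reactants: 25 (5R,7S,8S)-bridged ketone
Product: 26 (+)-4'-methoxyaquisinenone G
Conditions: Et2BOMe, THF/MeOH, −78 °C; NaBH4; AcOH quench, MeOH co-evaporation
Reagents that add atoms: none
Why: Narasaka–Prasad reduction; the 8-O–BEt2 borinate holds boron on the upper face beside the C6 carbonyl, so external hydride should enter from the dioxepine face flanked only by the two ether oxygens and give 6-OH syn to 8-OH (6S), while the vinylogous-ester carbonyls are not reduced at −78 °C.

**Compound list**
1 | kojic acid | OCc1cc(=O)c(O)co1 | starting material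
2 | 5-(benzyloxy)-2-(hydroxymethyl)-4H-pyran-4-one | OCc1cc(=O)c(OCc2ccccc2)co1 | intermediate
3 | 5-(benzyloxy)-4-oxo-4H-pyran-2-carbaldehyde | O=Cc1cc(=O)c(OCc2ccccc2)co1 | intermediate
4 | (4-methoxybenzyl)triphenylphosphonium chloride | COc1ccc(C[P+](c2ccccc2)(c2ccccc2)c2ccccc2)cc1.[Cl-] | starting material
5 | (4-methoxybenzylidene)triphenylphosphorane (ylide, not isolated) | COc1ccc(C=P(c2ccccc2)(c2ccccc2)c2ccccc2)cc1 | intermediate
6 | 5-(benzyloxy)-2-[2-(4-methoxyphenyl)ethenyl]-4H-pyran-4-one (E/Z mixture) | COc1ccc(C=Cc2cc(=O)c(OCc3ccccc3)co2)cc1 | intermediate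
7 | 5-hydroxy-2-[2-(4-methoxyphenyl)ethyl]-4H-pyran-4-one | COc1ccc(CCc2cc(=O)c(O)co2)cc1 | intermediate
8 | formaldehyde | C=O | starting material
9 | 3-hydroxy-2-(hydroxymethyl)-6-[2-(4-methoxyphenyl)ethyl]-4H-pyran-4-one | COc1ccc(CCc2cc(=O)c(O)c(CO)o2)cc1 | intermediate
10 | 2-(hydroxymethyl)-6-[2-(4-methoxyphenyl)ethyl]-4-oxo-4H-pyran-3-yl trifluoromethanesulfonate | COc1ccc(CCc2cc(=O)c(OS(=O)(=O)C(F)(F)F)c(CO)o2)cc1 | intermediate
11 | 2-formyl-6-[2-(4-methoxyphenyl)ethyl]-4-oxo-4H-pyran-3-yl trifluoromethanesulfonate | COc1ccc(CCc2cc(=O)c(OS(=O)(=O)C(F)(F)F)c(C=O)o2)cc1 | intermediate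
12 | 2'-hydroxy-4',5'-dimethoxyacetophenone | CC(=O)c1cc(OC)c(OC)cc1O | starting material
13 | ethyl 3-phenylpropanoate | CCOC(=O)CCc1ccccc1 | starting material
14 | 1-(2-hydroxy-4,5-dimethoxyphenyl)-5-phenylpentane-1,3-dione (not isolated) | COc1cc(O)c(C(=O)CC(=O)CCc2ccccc2)cc1OC | intermediate
15 | 6,7-dimethoxy-2-(2-phenylethyl)-4H-chromen-4-one | COc1cc2oc(CCc3ccccc3)cc(=O)c2cc1OC | intermediate
16 | 6,7-dihydroxy-2-(2-phenylethyl)-4H-chromen-4-one | Oc1cc2oc(CCc3ccccc3)cc(=O)c2cc1O | intermediate
17 | tert-butyl bromoacetate | CC(C)(C)OC(=O)CBr | starting material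
18 | tert-butyl {[6-hydroxy-4-oxo-2-(2-phenylethyl)-4H-chromen-7-yl]oxy}acetate | CC(C)(C)OC(=O)COc1cc2oc(CCc3ccccc3)cc(=O)c2cc1O | intermediate
19 | methyl bromoacetate | COC(=O)CBr | starting material
20 | tert-butyl methyl diester: 2-(2-phenylethyl)chromone with OCH2CO2tBu at C7 and OCH2CO2Me at C6 | CC(C)(C)OC(=O)COc1cc2oc(CCc3ccccc3)cc(=O)c2cc1OCC(=O)OC | intermediate
21 | tert-butyl dioxepinone β-keto ester: O-6B and O-7B of 2-(2-phenylethyl)chromone joined by CH2–C(=O)–CH(CO2tBu), ester-bearing CH on O-7B (racemic, enolisable) | CC(C)(C)OC(=O)C1Oc2cc3oc(CCc4ccccc4)cc(=O)c3cc2OCC1=O | intermediate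
22 | dioxepinone β-keto acid: as 21 with CO2H in place of CO2tBu | OC(=O)C1Oc2cc3oc(CCc4ccccc4)cc(=O)c3cc2OCC1=O | intermediate
23 | quaternary keto acid: 22 carrying the 2-formyl-6-[2-(4-methoxyphenyl)ethyl]-4-oxo-4H-pyran-3-yl group on the carboxyl-bearing carbon (racemic, not isolated) | COc1ccc(CCc2cc(=O)c(C3(C(=O)O)Oc4cc5oc(CCc6ccccc6)cc(=O)c5cc4OCC3=O)c(C=O)o2)cc1 | intermediate
24 | open keto aldehyde: 23 after loss of CO2, C5–H epimerising (not isolated) | COc1ccc(CCc2cc(=O)c(C3Oc4cc5oc(CCc6ccccc6)cc(=O)c5cc4OCC3=O)c(C=O)o2)cc1 | intermediate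
25 | (5R,7S,8S)-bridged ketone: 8-hydroxy-2-[2-(4-methoxyphenyl)ethyl]-7,8-dihydro-4H-chromene-4,6(5H)-dione whose C5 and C7 carry O-7B and O-6B of 2-(2-phenylethyl)chromone | COc1ccc(CCc2cc(=O)c3c(o2)[C@@H](O)[C@@H]2Oc4cc5c(=O)cc(CCc6ccccc6)oc5cc4O[C@H]3C2=O)cc1 | intermediate
26 | (+)-4'-methoxyaquisinenone G, (5R,6S,7R,8S) | COc1ccc(CCc2cc(=O)c3c(o2)[C@@H](O)[C@@H]2Oc4cc5c(=O)cc(CCc6ccccc6)oc5cc4O[C@H]3[C@@H]2O)cc1 | target

**Totals**
Total steps: 15. Longest linear sequence: 9 (steps 1–7, 14, 15); the chromone branch is 8 (steps 8–13, 14, 15).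

**Steps most likely to fail**

1. Step 14 (Proposed new method). What may go wrong: decarboxylation of the keto acid before C–C bond formation, decarboxylative addition at the formyl carbon instead of C4a, and slow C5 epimerisation or weak catalyst discrimination in the ring-closing aldol (low enantiomeric purity). Fallback with known chemistry, setting out from 21 (with 11) and coming back at 26: the ester is kept so that nothing can decarboxylate and the stereocentre is set by asymmetric phase-transfer vinylic substitution instead of by the dynamic aldol. 21 and 11 with N-(9-anthracenylmethyl)cinchonidinium or -cinchoninium bromide (the pseudoenantiomer that gives the (5R) product) and Cs2CO3 in toluene/CHCl3 at −30 °C should give the quaternary tert-butyl ester keto aldehyde F1 with C5 fixed. Catalytic DBU in THF should then close the aldol to the bridged β-keto ester F2. Et2BOMe/NaBH4 should give the diol ester F3, and CF3CO2H the bridgehead acid F4. Photoredox hydrodecarboxylation (9-mesityl-10-methylacridinium tetrafluoroborate, (PhS)2, 2,6-lutidine, CF3CH2OH, blue light) should replace CO2H by H at the bridgehead, where only retention is possible, and deliver 26.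

2. Step 12. What may go wrong: ring closure in the wrong sense (enolate of the methyl ester arm attacking the tert-butyl ester) or ester exchange, giving regioisomeric β-keto esters. Fallback, setting out from 18 and coming back at 21: the 6-OH is alkylated with 2-bromo-N-methoxy-N-methylacetamide (K2CO3, acetone) to the Weinreb amide ester F5. LiN(SiMe3)2 in THF at −78 °C should then let only the tert-butyl ester enolate acylate, at the amide through its chelated tetrahedral intermediate, giving 21 with no second ester to compete.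

3. Step 15. What may go wrong: poor facial selectivity of hydride delivery if the borinate does not shield the upper face, or hydride delivery from the 8-oxygen. Fallback, setting out from 25 and coming back at 26: the 8-OH is silylated (tBuMe2SiOTf, 2,6-lutidine, CH2Cl2, −78 °C) to the 8-O-silyl ketone F6. NaBH4 in MeOH at −40 °C should attack from the face away from the silyl ether to give the 8-O-silyl alcohol F7. Bu4NF buffered with AcOH should then release 26.

**Further compounds**
F1 | step 14 | quaternary tert-butyl ester keto aldehyde (as 23 with CO2tBu, C5 configured) | COc1ccc(CCc2cc(=O)c([C@@]3(C(=O)OC(C)(C)C)Oc4cc5oc(CCc6ccccc6)cc(=O)c5cc4OCC3=O)c(C=O)o2)cc1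
F2 | step 14 | bridged β-keto ester (as 25 with CO2tBu at C5) | COc1ccc(CCc2cc(=O)c3c(o2)[C@@H](O)[C@@H]2Oc4cc5c(=O)cc(CCc6ccccc6)oc5cc4O[C@@]3(C(=O)OC(C)(C)C)C2=O)cc1
F3 | step 14 | diol ester (as 26 with CO2tBu at C5) | COc1ccc(CCc2cc(=O)c3c(o2)[C@@H](O)[C@@H]2Oc4cc5c(=O)cc(CCc6ccccc6)oc5cc4O[C@@]3(C(=O)OC(C)(C)C)[C@@H]2O)cc1
F4 | step 14 | bridgehead acid (as 26 with CO2H at C5) | COc1ccc(CCc2cc(=O)c3c(o2)[C@@H](O)[C@@H]2Oc4cc5c(=O)cc(CCc6ccccc6)oc5cc4O[C@@]3(C(=O)O)[C@@H]2O)cc1
F5 | step 12 | Weinreb amide ester (as 20 with C(=O)N(OMe)Me in place of CO2Me) | CC(C)(C)OC(=O)COc1cc2oc(CCc3ccccc3)cc(=O)c2cc1OCC(=O)N(C)OC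
F6 | step 15 | 8-O-tert-butyldimethylsilyl ether of 25 | COc1ccc(CCc2cc(=O)c3c(o2)[C@@H](O[Si](C)(C)C(C)(C)C)[C@@H]2Oc4cc5c(=O)cc(CCc6ccccc6)oc5cc4O[C@H]3C2=O)cc1
F7 | step 15 | 8-O-tert-butyldimethylsilyl ether of 26 | COc1ccc(CCc2cc(=O)c3c(o2)[C@@H](O[Si](C)(C)C(C)(C)C)[C@@H]2Oc4cc5c(=O)cc(CCc6ccccc6)oc5cc4O[C@H]3[C@@H]2O)cc1
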